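The first chemist at this flask holds that each pre-initiator begins a chain, while the second holds that the impurity takes its share first and that chains come from what stays over.

    free monomer + initiator → living end + monomer in chains (k1 = 0.590 L mol⁻¹ h⁻¹)
    free monomer + living end → monomer in chains + living end, rate k2*[living end]*[free monomer] (k2 = 4.60 L mol⁻¹ h⁻¹)
    initiator + impurity → spent initiator (k3 = 466 L mol⁻¹ h⁻¹)
    pre-initiator → initiator (k4 = 0.0644 h⁻¹)

free monomer 0.050 M; pre-initiator 7 mol%; impurity 1.5 mM; time 10 d

- average number of monomer units in a chain (chains begun, living or dead) at 10 d
- part of the free monomer that has reacted at 10 d

Both argue by the turnover count, which is the growth constant times the living ends times their working time, so that it counts the e-fold falls of the free monomer in a pseudo-first-order decay. For the working time I take the run less a lag of 49.4 h, the mean wait for unmasking plus the mean wait for initiation at the starting monomer. The first chemist counts 3.50 mM of chains, which gives 3.07 turnovers, 95.3 % reacted and about 13.6 units per chain. The second chemist answers that, at the charged concentrations, initiator has a half-life of 0.99 h against impurity but 0.98 d against free monomer, so the chains number the surplus, 2.00 mM. I side with the second, and my turnover count 1.75 gives 82.7 % reacted and 20.7 units per chain.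

The forecast, on the second chemist's side, says 82 % and 20.7, since “the impurity scavenges nearly 1.5 mM of it almost immediately”.

The flask gives 81.1 % and 21.1, which is the second chemist's outcome. The first chemist's view stands nearer in the neighbour with 0.20 M of free monomer, where impurity matches 10.7 % of the pre-initiator, against 42.9 % in this flask, and where living end at 10.0 d is 78.3 % of the pre-initiator charged, against 55.0 % in this flask. The forecast's numbers stop holding in the neighbour with 4.2 mol% of pre-initiator, where the surplus is 0.600 mM. The same lag then gives 0.526 turnovers, 40.9 % reacted and 34.1 units per chain. At 10.0 d that neighbour stands at 40.1 % reacted and 33.7 units per chain, with 5.96 × 10⁻⁴ M of living end.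

The constants used here belong to no real substance; the run is a simulation.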